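**Retrosynthetic overview**
1. Target 31 ⇒ dioxane alcohol 29 ⇒ open-chain silyl peroxide mesylate 26. The 1,2-dioxane is closed last, by SN2 attack of the C13 peroxide on C3'. C13–OO comes from cobalt/O2/silane peroxidation of a C13=C5' alkene, C2'/C3' from an Evans syn-aldol, and C5'–C3' from a Wittig reaction on methyl ketone 14.
2. 14 ⇒ 8(9)-ene 9: the oxygen is moved from C8 to C9 by α-epoxidation, epoxide-to-allylic-alcohol isomerisation and HAT hydrogenation (9α-OH, 8α-CH3).
3. 9 ⇒ tricyclic enol ether 8 (acid opening of the pyran) ⇒ (E,E)-farnesylacetone 7 by enzymatic tricyclisation; 7 from (E,E)-farnesol and ethyl acetoacetate.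
4. Feature: rings A and B with C11, C12, C13 and the methyl groups on C4, C8, C10 and C13 (18 carbons) are atom for atom farnesylacetone. Ring order: rings A and B and a temporary dihydropyran together (step 4), pyran opened (step 5), 1,2-dioxane last (step 18).

Key step: step 4

Numbering: decalin and linker carbons carry labdane numbers (C1–C13; C17 is the methyl carbon on C8); the five carbons added later are C1' (carboxyl), C2', C3' (dioxane CH–O), C4', C5' (dioxane CH2 next to C13). Dec = (1R,2R,4aS,8aS)-1-hydroxy-2,5,5,8a-tetramethyldecahydronaphthalen-1-yl.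
Assumption: no nearby stereocentre can bias C13 in step 16, so both C13 epimers are assumed to form and to be separable on silica as the dioxane alcohols in step 18.

Step 1
Reactants: 1 (2E,6E)-farnesol
Product: 2 (2E,6E)-farnesyl bromide
Conditions: PBr3 (0.4 equiv), Et2O, −10 to 0 °C
Reagents that add atoms: phosphorus tribromide, BrP(Br)Br
Why: Bromination of a primary allylic alcohol through its phosphite ester (SN2 by bromide) at low temperature should keep both (E)-alkenes and avoid allylic transposition.

Step 2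
Reactants: 2 (2E,6E)-farnesyl bromide; 3 ethyl acetoacetate
Product: 5 ethyl (4E,8E)-2-acetyl-5,9,13-trimethyltetradeca-4,8,12-trienoate, via sodium enolate 4 (not isolated)
Conditions: NaH, THF, 0 °C; then 2, 0 °C to rt
Reagents that add atoms: none
Why: Acetoacetic ester alkylation, in which the stabilised enolate C-alkylates the primary allylic bromide by SN2 without touching the alkene geometry; an excess of 3 limits dialkylation.

Step 3
Reactants: 5 ethyl (4E,8E)-2-acetyl-5,9,13-trimethyltetradeca-4,8,12-trienoate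
Product: 7 (5E,9E)-6,10,14-trimethylpentadeca-5,9,13-trien-2-one ((E,E)-farnesylacetone), via β-keto acid 6 (not isolated)
Conditions: 2 M NaOH, MeOH, 50 °C; then 2 M HCl to pH 3, 60 °C
Reagents that add atoms: none
Why: Saponification followed by thermal decarboxylation of the β-keto acid (acetoacetic ester ketone synthesis) leaves the trisubstituted alkenes untouched.

Step 4
Reactants: 7 (5E,9E)-farnesylacetone
Product: 8 tricyclic enol ether (8α,13-epoxy-14,15-dinorlabd-12-ene, sclareol oxide; (4aR,6aS,10aS,10bR)-3,4a,7,7,10a-pentamethyl-4a,5,6,6a,7,8,9,10,10a,10b-decahydro-1H-benzo[f]chromene)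
Conditions: recombinant squalene–hopene cyclase from Alicyclobacillus acidocaldarius (E. coli whole cells), citrate buffer pH 6.0, 0.2% Triton X-100, 50 °C
Reagents that add atoms: none
Why: The active-site aspartic acid of the cyclase protonates C3 of the terminal C3=C4 alkene on one enantiotopic face, and the chain, held in a chair–chair fold, collapses in a cationic cascade (C4 cation to C5, C10 cation to C9, C8 cation to the ketone oxygen, loss of H12); the closest known reaction type is the squalene–hopene cyclase cyclisation of homofarnesol to ambroxide and of isoprenoid methyl ketones to cyclic enol ethers. Ring A closes 6-endo (C4–C5), ring B closes 6-endo (C9–C10), and the dihydropyran closes by attack of the carbonyl oxygen on the C8 cation (six-membered, C8–O) followed by deprotonation to the C12=C13 enol ether. C5 and C10 arise by anti addition across the (E)-C5=C10 alkene in a chair, which gives the trans ring fusion (5α-H, 10β-CH3). C9 and C8 arise by anti addition of C10 and oxygen across the (E)-C8=C9 alkene (9α-H, 8α-O), and the absolute sense of all four centres is fixed by the enzyme pocket through the face of protonation. The step needs complete (E,E) geometry in 7, which steps 1–3 secure from geometrically pure farnesol, and clean termination, which the ketone oxygen secures as an internal nucleophile. C8 and C9 are erased in step 5, so only C5 and C10 have to last, and no later step touches them.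

Step 5
Reactants: 8 tricyclic enol ether
Product: 9 14,15-dinorlabd-8-en-13-one (4-[(4aS,8aS)-2,5,5,8a-tetramethyl-3,4,4a,5,6,7,8,8a-octahydronaphthalen-1-yl]butan-2-one)
Conditions: TsOH·H2O (0.1 equiv), toluene, 110 °C
Reagents that add atoms: none
Why: Acid-catalysed isomerisation: C12 protonation gives the C13 oxocarbenium ion, heterolysis of its C8–O bond releases the methyl ketone and the tertiary C8 cation, and E1 loss of H9 gives the tetrasubstituted 8(9)-alkene, expected to be the thermodynamic product; C8 and C9 are erased on purpose.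

Step 6
Reactants: 9 14,15-dinorlabd-8-en-13-one
Product: 10 13,13-ethylenedioxy-14,15-dinorlabd-8-ene (1,3-dioxolane ketal of 9)
Conditions: ethylene glycol, TsOH (cat.), benzene, reflux, Dean–Stark
Reagents that add atoms: ethylene glycol, OCCO
Why: Acid-catalysed ketalisation with azeotropic removal of water masks the enolisable ketone for the strong base of step 8; the tetrasubstituted alkene is already the stable isomer and should not move.

Step 7
Reactants: 10 13,13-ethylenedioxy-14,15-dinorlabd-8-ene
Product: 11 8α,9α-epoxy-13,13-ethylenedioxy-14,15-dinorlabdane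
Conditions: mCPBA, NaHCO3, CH2Cl2, 0 °C
Reagents that add atoms: 3-chloroperoxybenzoic acid, O=C(OO)c1cccc(Cl)c1
Why: Prilezhaev epoxidation of the electron-rich tetrasubstituted alkene from the α face, because the β face is screened by the axial C10 methyl group, places oxygen 8α,9α; NaHCO3 protects ketal and epoxide from the acid by-product.

Step 8
Reactants: 11 8α,9α-epoxy-13,13-ethylenedioxy-14,15-dinorlabdane
Product: 12 13,13-ethylenedioxy-14,15-dinorlabd-8(17)-en-9α-ol
Conditions: LiNEt2 (4 equiv), Et2O–hexane, reflux; H2O quench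
Reagents that add atoms: none
Why: Base-promoted isomerisation of an epoxide to an allylic alcohol by syn β-elimination: the lithium amide bound to the epoxide oxygen removes the least hindered proton, that of the C17 methyl group, so the C8–O bond breaks and oxygen stays on C9 with its α configuration; loss of H7 instead would give the 7-ene, which converges on the same product in step 9.

Step 9
Reactants: 12 13,13-ethylenedioxy-14,15-dinorlabd-8(17)-en-9α-ol
Product: 13 13,13-ethylenedioxy-8α-methyl-14,15-dinorlabdan-9α-ol (8β-H)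
Conditions: Mn(dpm)3 (0.1 equiv; dpm = dipivaloylmethanate), PhSiH3, t-BuOOH, i-PrOH, 22 °C
Reagents that add atoms: none
Why: Manganese-hydride hydrogen-atom-transfer hydrogenation: H• adds to C17 to give the tertiary C8 radical, which takes up the second hydrogen axially so that the methyl group ends equatorial (8α-CH3, 8β-H), the thermodynamic epimer that avoids a 1,3-diaxial clash with the C10 methyl group and the opposite of what surface hydrogenation from the open α face would give.

Step 10
Reactants: 13 13,13-ethylenedioxy-8α-methyl-14,15-dinorlabdan-9α-ol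
Product: 14 4-Dec-butan-2-one (9α-hydroxy-8α-methyl-14,15-dinorlabdan-13-one)
Conditions: PPTS (0.2 equiv), acetone–H2O (10:1), 50 °C
Reagents that add atoms: water, O
Why: Mild acid-catalysed acetal hydrolysis in wet acetone frees the methyl ketone, which equilibrates with its five-membered hemiketal through the 9α-OH; PPTS is too weak to ionise the tertiary alcohol.

Step 11
Reactants: 14 4-Dec-butan-2-one; 15 (3-hydroxypropyl)triphenylphosphonium bromide
Product: 17 (3E/Z)-4-methyl-6-Dec-hex-3-en-1-ol, via oxido ylide 16 (not isolated)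
Conditions: 15 (4 equiv), n-BuLi (8 equiv), THF, −20 °C to rt; then 14, rt to 50 °C
Reagents that add atoms: none
Why: Wittig olefination of the methyl ketone with a γ-oxido ylide, where excess ylide covers the acidic 9-OH and reopens the hemiketal; the E/Z mixture is of no consequence because C13 becomes sp3 through a planar radical in step 16.

Step 12
Reactants: 17 (3E/Z)-4-methyl-6-Dec-hex-3-en-1-ol
Product: 18 (3E/Z)-4-methyl-6-Dec-hex-3-enal
Conditions: Dess–Martin periodinane, NaHCO3, CH2Cl2, 0 °C; used crude
Reagents that add atoms: none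
Why: Dess–Martin oxidation of the primary alcohol under buffered, non-basic conditions; the tertiary 9-OH cannot be oxidised, and the β,γ-unsaturated aldehyde is used at once so that the alkene does not move into conjugation.

Step 13
Reactants: 18 (3E/Z)-4-methyl-6-Dec-hex-3-enal; 19 (S)-4-benzyl-3-propionyloxazolidin-2-one
Product: 22 (4S)-4-benzyl-3-[(2S,3R,5E/Z)-3-hydroxy-2,6-dimethyl-8-Dec-oct-5-enoyl]oxazolidin-2-one, via boron enolate 20 (not isolated), via boron aldolate 21 (not isolated)
Conditions: 19 (1.5 equiv), Bu2BOTf, i-Pr2NEt, CH2Cl2, −78 to 0 °C; then 18, −78 to −10 °C; pH 7 buffer, MeOH, 30% H2O2, 0 °C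
Reagents that add atoms: none
Why: Evans syn-aldol: the (Z)-boron enolate reacts through a closed Zimmerman–Traxler chair on the enolate face away from the benzyl group, which sets C2' (S) and C3' (R, 2',3'-syn) under auxiliary control, independent of the remote decalin.

Step 14
Reactants: 22 Evans aldol adduct
Product: 23 (2R,3R,5E/Z)-2,6-dimethyl-8-Dec-oct-5-ene-1,3-diol
Conditions: LiBH4, MeOH (2 equiv), THF, 0 °C
Reagents that add atoms: none
Why: Reductive cleavage of the N-acyl oxazolidinone with LiBH4 gives the primary alcohol without touching C2' or C3', so that C1' cannot later trigger β-elimination of the C3' leaving group.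

Step 15
Reactants: 23 (2R,3R,5E/Z)-2,6-dimethyl-8-Dec-oct-5-ene-1,3-diol
Product: 24 1-O-tert-butyldimethylsilyl ether of 23
Conditions: TBSCl (1.05 equiv), imidazole, CH2Cl2, −10 to 0 °C
Reagents that add atoms: tert-butyldimethylsilyl chloride, CC(C)(C)[Si](C)(C)Cl
Why: Silylation is selective on steric grounds for the primary C1'-OH over the secondary C3'-OH and the hindered tertiary C9-OH.

Step 16
Reactants: 24 1-O-TBS ether of 23
Product: 25 (2R,3R)-1-(tert-butyldimethylsilyloxy)-2,6-dimethyl-8-Dec-6-(triethylsilylperoxy)octan-3-ol (both C13 epimers)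
Conditions: Co(acac)2 (0.1 equiv), Et3SiH (3 equiv), O2 (1 atm), ClCH2CH2Cl, 20 °C
Reagents that add atoms: dioxygen, O=O; triethylsilane, CC[SiH](CC)CC
Why: Mukaiyama–Isayama hydroperoxysilylation: a cobalt hydride transfers H• to C5', the tertiary C13 radical traps O2 and the peroxyl is silylated, fully Markovnikov; the planar radical is remote from every stereocentre, so both C13 epimers must be expected in similar amounts and are carried together to step 18.

Step 17
Reactants: 25 triethylsilyl peroxide alcohol
Product: 26 C3' methanesulfonate of 25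
Conditions: MsCl, Et3N, CH2Cl2, −20 °C
Reagents that add atoms: methanesulfonyl chloride, CS(=O)(=O)Cl
Why: Sulfonylation of the only unhindered free hydroxyl (C3') with retention; the tertiary C9-OH is too hindered, and the silyl peroxide is inert to MsCl and amine.

Step 18
Reactants: 26 silyl peroxide mesylate
Product: 29 (2R)-2-[(3S,6S)-6-methyl-6-(2-Dec-ethyl)-1,2-dioxan-3-yl]propan-1-ol, via hydroperoxide 27 (not isolated), via silyl-protected dioxane 28 (not isolated)
Conditions: Bu4NF (3 equiv), THF, 0 °C to rt; chromatography on silica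
Reagents that add atoms: none
Why: Fluoride cleaves the weak Si–OO bond first, the peroxide anion displaces the C3' mesylate in a 6-exo-tet intramolecular SN2 alkylation with inversion (C3' R to S, 2',3'-anti), and the same reagent then removes the TBS group; the (13S) diastereomer, with side chain and C12 chain both equatorial, is separated from its C13 epimer on silica.

Step 19
Reactants: 29 dioxane alcohol
Product: 31 (2S)-2-[(3S,6S)-6-methyl-6-(2-Dec-ethyl)-1,2-dioxan-3-yl]propanoic acid (CNP0328037.1), via aldehyde 30 (not isolated)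
Conditions: TEMPO (0.2 equiv), PhI(OAc)2 (2.5 equiv), MeCN–H2O (1:1), rt
Reagents that add atoms: water, O
Why: TEMPO-catalysed oxidation with PhI(OAc)2 takes the primary alcohol through the aldehyde hydrate to the acid under near-neutral conditions that spare the O–O bond, the tertiary alcohol and the α-stereocentre C2'.

**Compound list**
1 | (2E,6E)-farnesol | CC(C)=CCC/C(C)=C/CC/C(C)=C/CO | starting material
2 | (2E,6E)-farnesyl bromide | CC(C)=CCC/C(C)=C/CC/C(C)=C/CBr | intermediate
3 | ethyl acetoacetate | CCOC(=O)CC(C)=O | starting material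
4 | sodium enolate of ethyl acetoacetate | CCOC(=O)C=C(C)[O-].[Na+] | intermediate
5 | ethyl (4E,8E)-2-acetyl-5,9,13-trimethyltetradeca-4,8,12-trienoate | CCOC(=O)C(C/C=C(\C)CC/C=C(\C)CCC=C(C)C)C(C)=O | intermediate
6 | (4E,8E)-2-acetyl-5,9,13-trimethyltetradeca-4,8,12-trienoic acid | OC(=O)C(C/C=C(\C)CC/C=C(\C)CCC=C(C)C)C(C)=O | intermediate
7 | (5E,9E)-farnesylacetone | CC(=O)CC/C=C(\C)CC/C=C(\C)CCC=C(C)C | intermediate
8 | tricyclic enol ether (sclareol oxide) | CC1=CC[C@H]2[C@](C)(O1)CC[C@H]3C(C)(C)CCC[C@@]32C | intermediate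
9 | 14,15-dinorlabd-8-en-13-one | CC(=O)CCC1=C(C)CC[C@H]2C(C)(C)CCC[C@@]21C | intermediate
10 | 13,13-ethylenedioxy-14,15-dinorlabd-8-ene | CC1(CCC2=C(C)CC[C@H]3C(C)(C)CCC[C@@]32C)OCCO1 | intermediate
11 | 8α,9α-epoxy-13,13-ethylenedioxy-14,15-dinorlabdane | CC1(CC[C@@]23O[C@]2(C)CC[C@H]4C(C)(C)CCC[C@@]43C)OCCO1 | intermediate
12 | 13,13-ethylenedioxy-14,15-dinorlabd-8(17)-en-9α-ol | CC1(CC[C@@]2(O)C(=C)CC[C@H]3C(C)(C)CCC[C@@]32C)OCCO1 | intermediate
13 | 13,13-ethylenedioxy-8α-methyl-14,15-dinorlabdan-9α-ol | CC1(CC[C@@]2(O)[C@H](C)CC[C@H]3C(C)(C)CCC[C@@]32C)OCCO1 | intermediate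
14 | 4-Dec-butan-2-one | CC(=O)CC[C@@]1(O)[C@H](C)CC[C@H]2C(C)(C)CCC[C@@]21C | intermediate
15 | (3-hydroxypropyl)triphenylphosphonium bromide | OCCC[P+](c1ccccc1)(c1ccccc1)c1ccccc1.[Br-] | starting material
16 | lithium 3-(triphenylphosphoranylidene)propan-1-olate | [Li+].[O-]CCC=P(c1ccccc1)(c1ccccc1)c1ccccc1 | intermediate
17 | (3E/Z)-4-methyl-6-Dec-hex-3-en-1-ol | OCCC=C(C)CC[C@@]1(O)[C@H](C)CC[C@H]2C(C)(C)CCC[C@@]21C | intermediate
18 | (3E/Z)-4-methyl-6-Dec-hex-3-enal | O=CCC=C(C)CC[C@@]1(O)[C@H](C)CC[C@H]2C(C)(C)CCC[C@@]21C | intermediate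
19 | (S)-4-benzyl-3-propionyloxazolidin-2-one | CCC(=O)N1[C@@H](Cc2ccccc2)COC1=O | starting material
20 | (Z)-dibutylboron enolate of 19 | C/C=C(\OB(CCCC)CCCC)N1[C@@H](Cc2ccccc2)COC1=O | intermediate
21 | dibutylboron aldolate of 22 | C[C@H](C(=O)N1[C@@H](Cc2ccccc2)COC1=O)[C@H](OB(CCCC)CCCC)CC=C(C)CC[C@@]3(O)[C@H](C)CC[C@H]4C(C)(C)CCC[C@@]43C | intermediate
22 | (4S)-4-benzyl-3-[(2S,3R,5E/Z)-3-hydroxy-2,6-dimethyl-8-Dec-oct-5-enoyl]oxazolidin-2-one | C[C@H](C(=O)N1[C@@H](Cc2ccccc2)COC1=O)[C@H](O)CC=C(C)CC[C@@]3(O)[C@H](C)CC[C@H]4C(C)(C)CCC[C@@]43C | intermediate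
23 | (2R,3R,5E/Z)-2,6-dimethyl-8-Dec-oct-5-ene-1,3-diol | C[C@H](CO)[C@H](O)CC=C(C)CC[C@@]3(O)[C@H](C)CC[C@H]4C(C)(C)CCC[C@@]43C | intermediate
24 | 1-O-TBS ether of 23 | C[C@H](CO[Si](C)(C)C(C)(C)C)[C@H](O)CC=C(C)CC[C@@]3(O)[C@H](C)CC[C@H]4C(C)(C)CCC[C@@]43C | intermediate
25 | C13 triethylsilyl peroxide (both C13 epimers) | C[C@H](CO[Si](C)(C)C(C)(C)C)[C@H](O)CCC(C)(OO[Si](CC)(CC)CC)CC[C@@]3(O)[C@H](C)CC[C@H]4C(C)(C)CCC[C@@]43C | intermediate
26 | C3' mesylate of 25 (both C13 epimers) | C[C@H](CO[Si](C)(C)C(C)(C)C)[C@H](OS(C)(=O)=O)CCC(C)(OO[Si](CC)(CC)CC)CC[C@@]3(O)[C@H](C)CC[C@H]4C(C)(C)CCC[C@@]43C | intermediate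
27 | C13 hydroperoxide mesylate (both C13 epimers) | C[C@H](CO[Si](C)(C)C(C)(C)C)[C@H](OS(C)(=O)=O)CCC(C)(OO)CC[C@@]3(O)[C@H](C)CC[C@H]4C(C)(C)CCC[C@@]43C | intermediate
28 | TBS ether of dioxane alcohol 29 | C[C@H](CO[Si](C)(C)C(C)(C)C)[C@@H]1CC[C@@](C)(CC[C@@]3(O)[C@H](C)CC[C@H]4C(C)(C)CCC[C@@]43C)OO1 | intermediate
29 | (2R)-2-[(3S,6S)-6-methyl-6-(2-Dec-ethyl)-1,2-dioxan-3-yl]propan-1-ol | C[C@H](CO)[C@@H]1CC[C@@](C)(CC[C@@]3(O)[C@H](C)CC[C@H]4C(C)(C)CCC[C@@]43C)OO1 | intermediate
30 | (2S)-2-[(3S,6S)-6-methyl-6-(2-Dec-ethyl)-1,2-dioxan-3-yl]propanal | C[C@H](C=O)[C@@H]1CC[C@@](C)(CC[C@@]3(O)[C@H](C)CC[C@H]4C(C)(C)CCC[C@@]43C)OO1 | intermediate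
31 | (2S)-2-[(3S,6S)-6-methyl-6-(2-Dec-ethyl)-1,2-dioxan-3-yl]propanoic acid (CNP0328037.1) | C[C@H](C(=O)O)[C@@H]1CC[C@@](C)(CC[C@@]2(O)[C@H](C)CC[C@H]3C(C)(C)CCC[C@@]32C)OO1 | target

**Step count**
Total: 19 steps. Longest linear sequence: 19 steps from (2E,6E)-farnesol (15, 19 and 3 are bought).

**Three steps most likely to fail**

Step 4 (key step). The cascade may stall on a preparative scale through poor substrate uptake or product inhibition, or end early by deprotonation after one or two rings. The fallback replaces the enzymatic route to 8 by semisynthesis and therefore does not set out from a numbered compound (it stands in for 1–7). Commercial (−)-sclareol F1 is degraded at its vinyl carbinol side chain with KMnO4 in aqueous acetone to 8α-hydroxy-14,15-dinorlabdan-13-one F2. Catalytic TsOH in toluene then cyclodehydrates F2, and the fallback comes back to the route at 8.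

Step 8. The amide base may remove a C11 proton instead, with cleavage of the C9–O bond and loss of the oxygen from C9, or the hindered tetrasubstituted epoxide may not react at all. The fallback sets out from 10 and bypasses 11. A Schenck ene reaction with singlet oxygen (O2, tetraphenylporphyrin, visible light, CH2Cl2, 0 °C) attacks the α face of the 8(9)-alkene and gives 13,13-ethylenedioxy-9α-hydroperoxy-14,15-dinorlabd-8(17)-ene F3. Reduction with PPh3 then returns to the route at 12. The 7-ene regioisomer of the ene reaction is equally usable in step 9.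

Step 18. E2 loss of the mesylate, or base-induced Kornblum–DeLaMare fragmentation of the new peroxide, may compete with ring closure under basic fluoride. The fallback sets out from 23 and uses a leaving group that cannot eliminate. TsCl in pyridine gives the primary tosylate of 23 F4. KOt-Bu in THF closes it to the cis-2,3-disubstituted oxetane F5, with C3' retained. Co(acac)2, Et3SiH and O2 then give the oxetane silyl peroxide F6, and HF·pyridine frees the oxetane hydroperoxide F7. Catalytic TMSOTf in CH2Cl2 at −78 °C promotes the known intramolecular 6-exo opening of the oxetane at C3' by the hydroperoxide, with inversion; it releases the C1' alcohol and returns to the route at 29 after separation of the C13 epimer.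

**Further compounds**
F1 | step 4 | (−)-sclareol | C=C[C@](C)(O)CC[C@H]1[C@](C)(O)CC[C@H]2C(C)(C)CCC[C@@]21C
F2 | step 4 | 8α-hydroxy-14,15-dinorlabdan-13-one | CC(=O)CC[C@H]1[C@](C)(O)CC[C@H]2C(C)(C)CCC[C@@]21C
F3 | step 8 | 13,13-ethylenedioxy-9α-hydroperoxy-14,15-dinorlabd-8(17)-ene | CC1(CC[C@@]2(OO)C(=C)CC[C@H]3C(C)(C)CCC[C@@]32C)OCCO1
F4 | step 18 | primary tosylate of 23 | C[C@H](COS(=O)(=O)c1ccc(C)cc1)[C@H](O)CC=C(C)CC[C@@]3(O)[C@H](C)CC[C@H]4C(C)(C)CCC[C@@]43C
F5 | step 18 | cis-2,3-disubstituted oxetane from 23 | C[C@@H]1CO[C@@H]1CC=C(C)CC[C@@]3(O)[C@H](C)CC[C@H]4C(C)(C)CCC[C@@]43C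
F6 | step 18 | oxetane C13 triethylsilyl peroxide | C[C@@H]1CO[C@@H]1CCC(C)(OO[Si](CC)(CC)CC)CC[C@@]3(O)[C@H](C)CC[C@H]4C(C)(C)CCC[C@@]43C
F7 | step 18 | oxetane C13 hydroperoxide | C[C@@H]1CO[C@@H]1CCC(C)(OO)CC[C@@]3(O)[C@H](C)CC[C@H]4C(C)(C)CCC[C@@]43C
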